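**Assumption:** genipin (commercial, obtained from gardenia geniposide) is taken as the cheap chiral starting material. Iridoid numbering is used throughout: C1 acetal, O2, C3=C4, C5/C9 ring fusion, C10 on C8, C11 on C4; β = the face of H‑9. The route is designed on paper and has not been run.

## Retrosynthetic overview

1. Target 10 ⇐ 10‑O‑TBS ether 9 ⇐ lactol 8 ⇐ dienol 5: late acylations, with C11 CO2Me → CH2OAc done only after the oxidations so the enol ether stays deactivated.
2. Key step, 5 ⇐ 4: a singlet‑oxygen ene reaction (concerted, suprafacial, pericyclic) forms the C7–O bond and moves the alkene to C5=C6 in one operation. It is an ene reaction, not a cycloaddition or sigmatropic shift; no sound variant of those delivers 7β‑O together with C5=C6 from genipin.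
3. 4 ⇐ 2: anti‑hydroxyselenation of the genipin C7=C8 bond (OH onto C8 from the α face), then selenoxide syn‑elimination to C6=C7.
4. Rings: none is built. The fused dihydropyran and cyclopentene are bought in genipin (1). C9 is bought, C8 then C7 are set by the substrate, C5 becomes sp2, and C1 is re‑set on acylation.

## Route

**Step 1**
Reactants: 1, genipin
Product: 2, 1β,10‑bis‑O‑TBS‑genipin
Conditions: TBSCl (3 equiv), imidazole, DMAP (cat.), DMF, rt
Reagents that add atoms: TBSCl, CC(C)(C)[Si](C)(C)Cl
Why: Silylation of the primary allylic OH and the lactol OH (silyl acetal) protects C10‑OH for the whole route and masks the lactol against DIBAL; the C1 anomer ratio is immaterial because C1 is re‑set in step 8.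

**Step 2**
Reactants: 2, 1β,10‑bis‑O‑TBS‑genipin
Product: 3, 7β‑phenylselanyl‑8α‑hydroxy‑7,8‑dihydro adduct (C10H2OTBS β on C8)
Conditions: PhSeCl (1.2 equiv), NaHCO3, MeCN–H2O (5:1), 0 °C
Reagents that add atoms: PhSeCl, Cl[Se]c1ccccc1; water, O
Why: Markovnikov anti‑hydroxyselenation, in which the seleniranium ion forms on the convex β face and water opens it at tertiary C8 from the α face, setting 8α‑OH and 7β‑SePh; the ester‑deactivated enol ether does not compete.

**Step 3**
Reactants: 3, hydroxyselenide
Product: 4, Δ6 tertiary allylic alcohol (C6=C7, 8α‑OH)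
Conditions: 30% H2O2, pyridine, THF, 0 °C → rt
Reagents that add atoms: none
Why: Selenoxide syn‑elimination (Ei) can only use H‑6β because C8 is quaternary, so the alkene moves to C6=C7 and C8 is untouched.

**Step 4**
Reactants: 4, Δ6 allylic alcohol
Product: 5, Δ3,5‑dienoate 7β,8α‑diol
Conditions: O2, TPP (cat.), hν (white LED), CH2Cl2, 0 °C; then PPh3, rt
Reagents that add atoms: O2, O=O (one O retained after PPh3 reduction)
Why: Schenck ene reaction in which H‑5 is the only allylic hydrogen, so oxygen must bond to C7 and the alkene shifts to C5=C6; the process is suprafacial and H‑5 is β, so the hydroperoxide (then OH) is delivered to the β face of C7.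

**Step 5**
Reactants: 5, dienoate diol
Product: 6, 7β,8α,11‑triol
Conditions: DIBAL‑H (5 equiv), CH2Cl2, −78 °C; Rochelle salt
Reagents that add atoms: none
Why: 1,2‑Reduction of the conjugated methyl ester to the C11 alcohol, with the silyl acetal and silyl ether inert and no stereocenter affected.

**Step 6**
Reactants: 6, triol
Product: 7, 11‑O‑acetate
Conditions: Ac2O (1.1 equiv), 2,4,6‑collidine, CH2Cl2, −20 °C
Reagents that add atoms: acetic anhydride, CC(=O)OC(C)=O
Why: Selective acylation of the primary allylic alcohol over the hindered secondary 7‑OH (next to quaternary C8) and the tertiary 8‑OH.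

**Step 7**
Reactants: 7, 11‑O‑acetate
Product: 8, lactol (1‑OH, 7β‑OH, 8α‑OH free; 10‑OTBS)
Conditions: TBAF (1.1 equiv), AcOH (1.2 equiv), THF, −20 °C
Reagents that add atoms: none
Why: Buffered fluoride cleaves the anomeric silyl acetal (lactolate leaving group) faster than the neopentyl primary TBS ether.

**Step 8**
Reactants: 8, lactol
Product: 9, 10‑O‑TBS derivative of the target
Conditions: isovaleric anhydride (4 equiv), Et3N, DMAP (0.3 equiv), CH2Cl2, 0 °C
Reagents that add atoms: isovaleric anhydride, CC(C)CC(=O)OC(=O)CC(C)C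
Why: DMAP‑catalysed acylation esterifies 7‑OH and the equilibrating lactol, which should react as its more stable 1β anomer (trans to C8, as in genipin and natural valepotriates) to give the 1β ester under substrate control; the tertiary 8‑OH is inert.

**Step 9**
Reactants: 9, 10‑O‑TBS derivative of the target
Product: 10, target
Conditions: HF·pyridine, pyridine, THF, 0 °C
Reagents that add atoms: none
Why: Buffered, non‑basic desilylation frees the primary 10‑OH without 7‑O→10‑O acyl migration or ionisation of the acid‑labile dienyl acetal esters.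

## Compound list

1 | Genipin, methyl (1R,4aS,7aS)‑1‑hydroxy‑7‑(hydroxymethyl)‑1,4a,5,7a‑tetrahydrocyclopenta[c]pyran‑4‑carboxylate | COC(=O)C1=CO[C@@H](O)[C@H]2[C@@H]1CC=C2CO | starting material

2 | 1β,10‑Bis‑O‑TBS‑genipin | COC(=O)C1=CO[C@@H](O[Si](C)(C)C(C)(C)C)[C@H]2[C@@H]1CC=C2CO[Si](C)(C)C(C)(C)C | intermediate

3 | Methyl 1β‑TBSO‑7β‑(phenylselanyl)‑8α‑hydroxy‑8β‑(TBSO‑methyl)‑irid‑3‑en‑11‑oate (H‑5β, H‑9β) | COC(=O)C1=CO[C@@H](O[Si](C)(C)C(C)(C)C)[C@H]2[C@@H]1C[C@H]([Se]c3ccccc3)[C@]2(O)CO[Si](C)(C)C(C)(C)C | intermediate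

4 | Methyl 1β‑TBSO‑8α‑hydroxy‑8β‑(TBSO‑methyl)‑irida‑3,6‑dien‑11‑oate | COC(=O)C1=CO[C@@H](O[Si](C)(C)C(C)(C)C)[C@H]2[C@@H]1C=C[C@]2(O)CO[Si](C)(C)C(C)(C)C | intermediate

5 | Methyl 1β‑TBSO‑7β,8α‑dihydroxy‑8β‑(TBSO‑methyl)‑irida‑3,5‑dien‑11‑oate | COC(=O)C1=CO[C@@H](O[Si](C)(C)C(C)(C)C)[C@H]2C1=C[C@H](O)[C@]2(O)CO[Si](C)(C)C(C)(C)C | intermediate

6 | 1β‑TBSO‑8β‑(TBSO‑methyl)‑irida‑3,5‑diene‑7β,8α,11‑triol | OCC1=CO[C@@H](O[Si](C)(C)C(C)(C)C)[C@H]2C1=C[C@H](O)[C@]2(O)CO[Si](C)(C)C(C)(C)C | intermediate

7 | 11‑O‑Acetyl derivative of 6 | CC(=O)OCC1=CO[C@@H](O[Si](C)(C)C(C)(C)C)[C@H]2C1=C[C@H](O)[C@]2(O)CO[Si](C)(C)C(C)(C)C | intermediate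

8 | 11‑O‑Acetyl‑10‑O‑TBS‑irida‑3,5‑diene‑1β,7β,8α‑triol (lactol) | CC(=O)OCC1=CO[C@@H](O)[C@H]2C1=C[C@H](O)[C@]2(O)CO[Si](C)(C)C(C)(C)C | intermediate

9 | 10‑O‑TBS derivative of the target | CC(=O)OCC1=CO[C@@H](OC(=O)CC(C)C)[C@H]2C1=C[C@H](OC(=O)CC(C)C)[C@]2(O)CO[Si](C)(C)C(C)(C)C | intermediate

10 | (1S,6S,7R,7aS)‑4‑(acetoxymethyl)‑7‑hydroxy‑7‑(hydroxymethyl)‑1,6,7,7a‑tetrahydrocyclopenta[c]pyran‑1,6‑diyl bis(3‑methylbutanoate) | CC(=O)OCC1=CO[C@@H](OC(=O)CC(C)C)[C@H]2C1=C[C@H](OC(=O)CC(C)C)[C@]2(O)CO | target

## Summary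

Total steps: 9. Longest linear sequence: 9 (fully linear from genipin).

Steps most likely to fail, with fallbacks:

1. **Step 4 (ene reaction).** A cis‑disubstituted cyclopentene reacts slowly with singlet oxygen, and the product diene may over‑oxidise. Fallback: the ionic two‑step equivalent — TMS‑protect 8‑OH, epoxidise C6=C7 with mCPBA from the convex β face, then open the epoxide with Et2AlTMP by syn removal of H‑5β to give the same 7β‑ol C5=C6 diene.
2. **Step 2 (hydroxyselenation).** Seleniranium formation is reversible, so face selectivity is not guaranteed. Fallback: NBS/H2O bromohydrin (irreversible β‑bromonium, water at C8 from α), base closure to the 7α,8α‑epoxide, then PhSeNa opening at C7 from the β face, which gives 3 by an unambiguous SN2 sequence.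
3. **Steps 7–8 (anomeric desilylation and acylation of the labile diene lactol).** Selectivity between the two TBS groups, lactol stability and the 1β preference are all uncertain. Fallback: change the C11 oxidation‑state strategy — convert the ester to the C11 aldehyde right after step 1 (DIBAL, then MnO2), install both isovalerates on the robust vinylogous‑formate series directly after the ene step, and only then reduce the aldehyde (NaBH4/CeCl3, low temperature), acetylate and desilylate.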